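In the stirred vessel of red, everything goes in together at 70 °C on dusk's charge, so red is the dusk run carried on from 12.0 h to 20 h.

in all of them: X 1.4 mol%

|  | D | Z | temperature | remark | time |
|---|---|---|---|---|---|
| dusk | 0.50 M | 0.90 equiv | 70 °C | run made earlier |  |
| autumn | 0.75 M | 0.90 equiv | 70 °C | run made earlier |  |
| green | 0.50 M (fed, over 12 h) | 0.900 equiv | 70 °C | all else is in the flask from the start; the feed brings no volume worth counting | 20 h |
| teal | 0.50 M | 0.900 equiv |  | everything together at the start at 40 °C, warmed to 70 °C at 12 h | 20 h |
| amber | 0.50 M | 0.900 equiv (fed, over 12 h) |  | the addition at 40 °C, then warmed to 70 °C; the feed brings no volume worth counting | 20 h |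
| red | 0.50 M | 0.900 equiv | 70 °C | everything together at the start | 20 h |

- dusk (time / h: E / %, D / %): 3.00: 18, 29; 6.00: 35, 11; 10.0: 47, 3; 12.0: 51, 0
- autumn (time / min: E / %, D / %): 15.0: 0, 86; 40.0: 7, 72; 80.0: 17, 49; 120: 26, 33

(each reading ± 2 percentage points)

1. the flask with the highest amount of E, in percent of the D charged ("all alike" if they lie within 1.5 percentage points) (green / teal / amber / red / all alike)
2. final E, as a percentage of the D charged, in green
3. final E, as a percentage of the D charged, in teal
4. final E, as a percentage of the D charged, in amber
5. final E, as a percentage of the D charged, in red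

I bracketed red first. From below, dusk read E (the product, from substrate D) at 51% at 12.0 h, and I took that E as staying. From above, E rose 12 percentage points over 4.00 h, then 4 points over the last 2.00 h. The last hourly gain was smaller than the one before, so holding it flat for the 8.00 h remaining gave my estimated cap on E of 67.0%.

To lift the floor I went to logarithms. The hourly rise fell by a factor of 1.50 between interval midpoints 3.00 h apart, which reads as a fade time of 7.40 h. The clock time left, weighted by that fade, I call the effective hours: 4.89 h at the last hourly rise. That put my estimated floor at 60.8%. Each reading scatters by 2 points, so the fade time is a loose reading, but I committed to 60.8% to 67.0%.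

The forecast put red first with 62%, inside my bracket (“E is 51% at 12 h and rising about 2%/h, fading, so about 62%”), and gave green 53%, teal 45% and amber 44%.

The flasks gave red 61.9%, green 59.5%, teal 50.3% and amber 49.3%, so red held the most E.

    Z + X + L → X + E (k = 0.0276 /M²/s, Ea = 41.0 kJ/mol)
    D + L → Q (k = 1.61 × 10⁻⁴ /M/s, Ea = 87.0 kJ/mol)
    D + X → X + L (k = 0.0129 /M/s, Ea = 71.0 kJ/mol)
    (constants at 70 °C)

In red, the half-life of D by its step to the intermediate L is 2.1 h at 1.74 h, shorter than the 4.89 h by which half of the E-making turnover up to 20 h is done. Red's 61.9% lies between 60.8% and 67.0%, the floor being dusk's last rise over 4.89 h. Green's E went from 28.3% at 10.0 h to 37.0% at 12.0 h, and that hourly rise over the same 4.89 h reckons 58.3% against the 59.5% green gave.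

The data stem from a simulated flask from invented constants, and the scatter is random.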